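Late times came first: I wanted the books on the starting material closed at 4.0 d, kept in per cent of its charge. The flask asked about is Sunday's run itself, followed further.

in all of them: starting material 0.065 M; capture agent 0.0195 M

|  | first nucleophile | solid second nucleophile | remark | time |
|---|---|---|---|---|
| Sunday's | 1.2 equiv | 2.5 equiv | the very flask that is asked about, followed so far |  |
| flask | 1.20 equiv | 2.50 equiv |  | 4.0 d |

- Sunday's (time / h: target / %, other capture product / %): 2.00: 3.0, 0.2; 6.00: 11.4, 0; 10.0: 14.5, 0.2; 15.0: 22.1, 0; 20.0: 27.2, 0.3; 30.0: 32.0, 0.4

(standard deviation of a reading: 1 percentage point)

- at the start none of the solid second nucleophile is in solution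
- a reading or a percentage of target counts all its forms, free or not

- ratio of target to other capture product at 2.5 h
- ratio of target to other capture product at 4.0 d
- which of target and other capture product there is more of at 4.0 d

Sunday's target reading at 30.0 h, 32.0%, stood above the capture agent's charge of 30.0%, so I took the starting material as limiting reagent.

The early end gave the pace. The target gained 22.1% by 15.0 h, then 9.9 percentage points in the next 15.0 h. If each equal interval brings the same fraction of the gain before it, the gains sum to a limit. I called this the ceiling, the level at which a first-order rise through those two gains stops: 40.0%. Its time constant is 18.7 h, and 4.0 d is 5.13 of those, so I joined the two ends there. Each gain carries the scatter, so the ceiling is rough.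

The other capture product read 0.4% at 30.0 h, inside one scatter of 1 point. I carried that pace forward, and the remainder closed the books:

| Entry at 4.0 d | Share of starting material |
|---|---|
| target | 40.0% |
| other capture product | 1.28% |
| unread | 58.7% |

So I committed to a ratio near 31.2 at 4.0 d, with the target ahead. I gave no ratio for 2.5 h, since the other capture product's early readings lie inside the scatter.

The forecast gave 60 (10 to 500) at 2.5 h and 8 (1 to 40) at 4.0 d, below my ratio, with target ahead: “The target probably still leads, though a late change after the capture agent runs out is possible.”

The flask gave 370 at 2.5 h and 31.1 at 4.0 d, with target ahead, 45.8% against 1.47%.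

    starting material → open intermediate (k = 6.86 × 10⁻⁴ min⁻¹)
    first nucleophile + open intermediate → target (k = 0.195 M⁻¹ min⁻¹)
    second nucleophile + open intermediate → other capture product (k = 0.0151 M⁻¹ min⁻¹)
    open intermediate → solvolysis product (k = 0.0113 min⁻¹)
    solid second nucleophile ⇌ second nucleophile, rate k5*(cs5 - [second nucleophile]) while solid is left; crystals form when [second nucleophile] > cs5 (solubility = 0.0510 M, k = 6.21 × 10⁻⁴ min⁻¹)
    starting material + target ⇌ idle adduct, settled at all times (K = 47.0 M⁻¹)
    open intermediate + capture agent → trapped intermediate (k = 0.00428 M⁻¹ min⁻¹)

My unread line held solvolysis product, 42.9% at 4.00 d. In the scheme the step to target carries c(first nucleophile) and the step to solvolysis product does not. So I set the ceiling against that solvolysis product, odds of 0.932, and scaled them by the charge for the neighbour flask at 0.16 M, which has the same equivalents. That gave odds of 2.30, a target share of 69.7% of target and solvolysis product together. That neighbour flask held 56.8% of target and 23.2% of solvolysis product at 4.00 d, a share of 71.0%.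

(The data were computed for an exercise.)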